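## Retrosynthetic overview

1. C13–C14 is cut last: a ketone-derived silylperoxy oxocarbenium ion on the decalin is joined to an E-alkenylboronate that already carries the (S)-butenolide. This new catalytic step makes the peroxide-bearing C13 centre; global desilylation then gives the target.
2. Ring B is closed second, by an aldol bond C6–C7 between a C5 formyl group and a C8 methyl ketone. The C8 carbinol follows by methylenation and hydration. The formyl group comes from the ring A ketone by epoxide formation and a 1,2-hydride shift.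
3. C9–C10 comes from a branched allylation of the ring A β-keto ester with a C7–C13 allylic carbonate.
4. Ring A is made first, in the key step: catalytic asymmetric ring expansion (1,2-alkyl shift with loss of N2) of 2-methylcyclopentanone with methyl 2-diazopropanoate. It creates the C4 quaternary centre (CH3, CO2Me) and the ketone on which the rest is built.
5. The butenolide ring is formed separately from acrolein and methyl propiolate (asymmetric alkynylation, then methylcuprate addition and lactonisation).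

Numbering used in names: decalin C1–C10 as in labdanes (C4 carries CH3 and CO2Me, C10 the angular CH3, C8 the carbinol CH3), side chain C11–C15, butenolide attached through C16; α is the face opposite the C10 methyl group.

Assumption: where a chiral catalyst or ligand is named, the enantiomer meant is the one that gives the configuration drawn in the SMILES; 2-methylcyclopentanone is used as the racemate.

## Route

Step 1
Reactants: 1 L-alanine methyl ester hydrochloride
Product: 2 methyl 2-diazopropanoate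
Conditions: isoamyl nitrite (1.2 equiv), AcOH (0.2 equiv), Et3N (1.0 equiv), CHCl3, reflux, 20 min
Reagents that add atoms: isoamyl nitrite, CC(C)CCON=O
Why: diazotisation of the α-amino ester, where loss of the α-proton from the diazonium ion gives the stabilised α-diazo ester (the alanine stereocentre is not needed).

Step 2
Reactants: 3 2-methylcyclopentanone (racemic); 2 methyl 2-diazopropanoate
Product: 4 methyl (1R)-1,3-dimethyl-2-oxocyclohexane-1-carboxylate (both C3 epimers)
Conditions: Sc(OTf)3 (5 mol%), chiral N,N'-dioxide ligand (6 mol%), CH2Cl2, −20 °C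
Reagents that add atoms: none
Why: catalytic asymmetric diazo ester ring expansion (Tiffeneau–Demjanov-type homologation), in which the diazo carbon adds to the Sc-bound carbonyl and the less substituted ring CH2 makes the 1,2-shift with loss of N2, so the inserted carbon becomes the C4 quaternary centre with its configuration set by the chiral scandium complex.

Step 3
Reactants: 5 hex-5-en-2-one
Product: 6 2-(but-3-en-1-yl)-2-methyl-1,3-dioxolane
Conditions: ethylene glycol, p-TsOH (cat.), benzene, reflux (Dean–Stark)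
Reagents that add atoms: ethylene glycol, OCCO
Why: acid-catalysed ketalisation masks the future C13 ketone against the enolate, ylide and hydride chemistry that follows.

Step 4
Reactants: 6 2-(but-3-en-1-yl)-2-methyl-1,3-dioxolane; 7 allyl methyl carbonate (3 equiv)
Product: 8 methyl (2E)-5-(2-methyl-1,3-dioxolan-2-yl)pent-2-en-1-yl carbonate
Conditions: second-generation Grubbs catalyst RuCl2(=CHPh)(PCy3)(H2IMes) (2 mol%), CH2Cl2, 40 °C
Reagents that add atoms: none
Why: olefin cross-metathesis of two unhindered terminal alkenes gives the E-disubstituted allylic carbonate under thermodynamic control.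

Step 5
Reactants: 4 methyl (1R)-1,3-dimethyl-2-oxocyclohexane-1-carboxylate; 8 methyl (2E)-5-(2-methyl-1,3-dioxolan-2-yl)pent-2-en-1-yl carbonate
Product: 9 methyl (1R,3R)-1,3-dimethyl-3-[(3S)-5-(2-methyl-1,3-dioxolan-2-yl)pent-1-en-3-yl]-2-oxocyclohexane-1-carboxylate (ring methyls cis)
Conditions: LiN(SiMe3)2, THF, −78 °C; then [Ir(cod)Cl]2 (2 mol%), (R,R,Ra)-phosphoramidite ligand (4 mol%, pre-activated with n-PrNH2), LiCl, THF, 25 °C
Reagents that add atoms: none
Why: iridium-catalysed branched-selective allylic alkylation (Tsuji–Trost type), where the ligand sets the CH(vinyl) centre C9 and the lithium enolate, chelated to the neighbouring ester so that the C4 methyl is pseudo-axial, is attacked anti to that methyl, which sets C10.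

Step 6
Reactants: 9 methyl (1R,3R)-1,3-dimethyl-3-[(3S)-5-(2-methyl-1,3-dioxolan-2-yl)pent-1-en-3-yl]-2-oxocyclohexane-1-carboxylate
Product: 11 methyl (1R,3R)-2-formyl-1,3-dimethyl-3-[(3S)-5-(2-methyl-1,3-dioxolan-2-yl)pent-1-en-3-yl]cyclohexane-1-carboxylate (C2 epimers), via spiro-epoxide 10 (not isolated)
Conditions: Me3S+ I−, n-BuLi, THF, −10 to 25 °C; then MgBr2·OEt2 (0.3 equiv), 40 °C
Reagents that add atoms: trimethylsulfonium iodide, C[S+](C)C.[I-]
Why: Corey–Chaykovsky epoxidation of the non-enolisable ketone followed by Meinwald rearrangement (Lewis acid opens the epoxide at the tertiary carbon, then a 1,2-hydride shift) gives the one-carbon-homologated aldehyde, whose C5 centre stays epimerisable and is fixed in step 8.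

Step 7
Reactants: 11 methyl (1R,3R)-2-formyl-1,3-dimethyl-3-[(3S)-5-(2-methyl-1,3-dioxolan-2-yl)pent-1-en-3-yl]cyclohexane-1-carboxylate
Product: 12 methyl 2-formyl-1,3-dimethyl-3-[5-(2-methyl-1,3-dioxolan-2-yl)-2-oxopentan-3-yl]cyclohexane-1-carboxylate (stereocentres as in 11)
Conditions: PdCl2 (10 mol%), CuCl (1 equiv), O2 (1 atm), DMF/H2O 7:1, 25 °C
Reagents that add atoms: water, O
Why: Tsuji–Wacker oxidation, where Markovnikov hydroxypalladation of the monosubstituted alkene gives the C8 methyl ketone without touching a stereocentre.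

Step 8
Reactants: 12 methyl 2-formyl-1,3-dimethyl-3-[5-(2-methyl-1,3-dioxolan-2-yl)-2-oxopentan-3-yl]cyclohexane-1-carboxylate
Product: 13 methyl 6α-hydroxy-4β,10β-dimethyl-9β-[2-(2-methyl-1,3-dioxolan-2-yl)ethyl]-8-oxo-5α-decalin-4α-carboxylate
Conditions: DBU (1.5 equiv), CH2Cl2, 0 to 25 °C, 12 h
Reagents that add atoms: none
Why: intramolecular aldol addition of the methyl ketone to the aldehyde closes ring B, and under these reversible conditions C5, C6 and C9 settle in the most stable arrangement (trans ring fusion, equatorial 6α-OH, equatorial side chain).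

Step 9
Reactants: 13 methyl 6α-hydroxy-4β,10β-dimethyl-9β-[2-(2-methyl-1,3-dioxolan-2-yl)ethyl]-8-oxo-5α-decalin-4α-carboxylate
Product: 14 methyl 6α-hydroxy-4β,10β-dimethyl-8-methylidene-9β-[2-(2-methyl-1,3-dioxolan-2-yl)ethyl]-5α-decalin-4α-carboxylate
Conditions: Zn, CH2Br2, TiCl4 (pre-formed Takai–Lombardo reagent), THF/CH2Cl2, 0 to 25 °C
Reagents that add atoms: dibromomethane, BrCBr
Why: Takai–Lombardo methylenation is non-basic, so the β-hydroxy ketone neither retro-aldolises nor dehydrates and no stereocentre is touched.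

Step 10
Reactants: 14 methyl 6α-hydroxy-4β,10β-dimethyl-8-methylidene-9β-[2-(2-methyl-1,3-dioxolan-2-yl)ethyl]-5α-decalin-4α-carboxylate
Product: 15 methyl 6α,8α-dihydroxy-4β,8β,10β-trimethyl-9β-[2-(2-methyl-1,3-dioxolan-2-yl)ethyl]-5α-decalin-4α-carboxylate
Conditions: Mn(dpm)3 (10 mol%; dpm = dipivaloylmethanate), PhSiH3 (2.5 equiv), O2 (1 atm), i-PrOH/CH2Cl2, 0 °C
Reagents that add atoms: dioxygen, O=O
Why: Mukaiyama hydration (metal-hydride hydrogen atom transfer), where H adds to the CH2 terminus and the tertiary C8 radical is trapped by O2 from the α face, away from the axial C10 methyl, giving 8α-OH and 8β-CH3.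

Step 11
Reactants: 15 methyl 6α,8α-dihydroxy-4β,8β,10β-trimethyl-9β-[2-(2-methyl-1,3-dioxolan-2-yl)ethyl]-5α-decalin-4α-carboxylate
Product: 16 methyl 6α,8α-bis(tert-butyldimethylsilyloxy)-4β,8β,10β-trimethyl-9β-[2-(2-methyl-1,3-dioxolan-2-yl)ethyl]-5α-decalin-4α-carboxylate
Conditions: TBSOTf (3 equiv), 2,6-lutidine (4 equiv), CH2Cl2, 0 to 25 °C
Reagents that add atoms: tert-butyldimethylsilyl triflate, CC(C)(C)[Si](C)(C)OS(=O)(=O)C(F)(F)F
Why: silyl ether formation protects both hydroxyl groups, which matters most for the 8-OH because it would otherwise trap the C13 cation as a cyclic ketal in steps 12 and 17.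

Step 12
Reactants: 16 methyl 6α,8α-bis(tert-butyldimethylsilyloxy)-4β,8β,10β-trimethyl-9β-[2-(2-methyl-1,3-dioxolan-2-yl)ethyl]-5α-decalin-4α-carboxylate
Product: 18 methyl 6α,8α-bis(tert-butyldimethylsilyloxy)-9β-(3-hydroperoxy-3-methoxybutyl)-4β,8β,10β-trimethyl-5α-decalin-4α-carboxylate (C13 epimers), via dimethyl ketal 17 (not isolated)
Conditions: HC(OMe)3 (5 equiv), MeOH, PPTS (10 mol%), 40 °C; then anhydrous H2O2 in Et2O (10 equiv), CSA (5 mol%), 0 °C
Reagents that add atoms: trimethyl orthoformate, COC(OC)OC; hydrogen peroxide, OO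
Why: transketalisation and then acid-catalysed perhydrolysis of the ketal through its oxocarbenium ion give the α-methoxy hydroperoxide, whose C13 configuration is irrelevant because the centre is ionised again in step 17.

Step 13
Reactants: 18 methyl 6α,8α-bis(tert-butyldimethylsilyloxy)-9β-(3-hydroperoxy-3-methoxybutyl)-4β,8β,10β-trimethyl-5α-decalin-4α-carboxylate
Product: 19 methyl 6α,8α-bis(tert-butyldimethylsilyloxy)-9β-[3-(tert-butyldimethylsilylperoxy)-3-methoxybutyl]-4β,8β,10β-trimethyl-5α-decalin-4α-carboxylate (C13 epimers)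
Conditions: TBSCl (1.5 equiv), imidazole (3 equiv), DMF, 0 °C
Reagents that add atoms: tert-butyldimethylsilyl chloride, CC(C)(C)[Si](C)(C)Cl
Why: O-silylation of the hydroperoxide gives the silyl monoperoxyketal, the established precursor of peroxycarbenium ions, and blocks acid-induced fragmentation of the free OOH.

Step 14
Reactants: 20 acrolein; 21 methyl propiolate
Product: 22 methyl (4S)-4-hydroxyhex-5-en-2-ynoate
Conditions: Me2Zn (3 equiv), (R,R)-ProPhenol (10 mol%), Ph3P=O (20 mol%), toluene, 4 °C; aq. NH4Cl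
Reagents that add atoms: none
Why: catalytic asymmetric zinc alkynylide addition to the enal (ProPhenol dinuclear zinc catalyst) sets the carbinol centre that becomes C16.

Step 15
Reactants: 22 methyl (4S)-4-hydroxyhex-5-en-2-ynoate
Product: 24 (5S)-5-ethenyl-4-methylfuran-2(5H)-one, via Z-hydroxy enoate 23 (not isolated)
Conditions: Me2CuLi (2.2 equiv), THF, −78 °C; then 1 M HCl, 0 to 25 °C
Reagents that add atoms: lithium dimethylcuprate, [Li+].C[Cu-]C
Why: syn-carbocupration of the ynoate places the ester cis to the carbinol carbon, so acidification lactonises to the butenolide while C16 is untouched.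

Step 16
Reactants: 24 (5S)-5-ethenyl-4-methylfuran-2(5H)-one
Product: 25 (5S)-4-methyl-5-[(E)-2-(4,4,5,5-tetramethyl-1,3,2-dioxaborolan-2-yl)ethenyl]furan-2(5H)-one
Conditions: vinylboronic acid pinacol ester (3 equiv), second-generation Hoveyda–Grubbs catalyst RuCl2(=CH-C6H4-2-O-iPr)(H2IMes) (5 mol%), CH2Cl2, 40 °C
Reagents that add atoms: vinylboronic acid pinacol ester, C=CB1OC(C)(C)C(C)(C)O1
Why: olefin cross-metathesis with the vinylboronate gives the E-alkenylboronate under thermodynamic control, and the electron-poor trisubstituted ring alkene does not take part.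

Step 17
Reactants: 19 methyl 6α,8α-bis(tert-butyldimethylsilyloxy)-9β-[3-(tert-butyldimethylsilylperoxy)-3-methoxybutyl]-4β,8β,10β-trimethyl-5α-decalin-4α-carboxylate; 25 (5S)-4-methyl-5-[(E)-2-(4,4,5,5-tetramethyl-1,3,2-dioxaborolan-2-yl)ethenyl]furan-2(5H)-one
Product: 26 6,8-bis-O-TBS, 13-OO-TBS derivative of the target (13R,14E,16S)
Conditions: chiral imidodiphosphorimidate Brønsted acid (5 mol%), 4 Å molecular sieves, toluene/CH2Cl2, −60 °C
Reagents that add atoms: none
Why: Proposed new method: catalytic asymmetric alkenylation of a ketone-derived peroxycarbenium ion — the confined chiral acid ionises the methoxy group of the silyl monoperoxyketal (the peroxide oxygen is the poorer leaving group and stabilises the cation), the released methanol and the chiral anion turn the alkenyl–B(pin) into a boronate that transfers its alkenyl group with retention of E geometry to one face of the planar C13 cation in the chiral ion pair (CH3 versus CH2R discrimination gives 13R, and both C13 epimers of 19 converge on the same ion), and formation of MeO–B(pin) returns the proton; the closest known reactions are Lewis-acid-mediated allylsilane additions to peroxycarbenium ions from monoperoxyketals and chiral-acid- or diol-catalysed additions of alkenylboronates to oxocarbenium ions.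

Step 18
Reactants: 26 6,8-bis-O-TBS, 13-OO-TBS derivative of the target
Product: 27 CNP0128148.1
Conditions: HF·pyridine, pyridine, THF, 0 to 25 °C
Reagents that add atoms: none
Why: fluoride-mediated desilylation under buffered conditions frees the two alcohols and the hydroperoxide without affecting the butenolide, the methyl ester or any stereocentre.

## Compound list

1 | L-alanine methyl ester hydrochloride | C[C@H](N)C(=O)OC.Cl | starting material
2 | methyl 2-diazopropanoate | COC(=O)C(C)=[N+]=[N-] | intermediate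
3 | 2-methylcyclopentanone (racemic) | CC1CCCC1=O | starting material
4 | methyl (1R)-1,3-dimethyl-2-oxocyclohexane-1-carboxylate (C3 epimers) | COC(=O)[C@]1(C)CCCC(C)C1=O | intermediate
5 | hex-5-en-2-one | CC(=O)CCC=C | starting material
6 | 2-(but-3-en-1-yl)-2-methyl-1,3-dioxolane | CC1(CCC=C)OCCO1 | intermediate
7 | allyl methyl carbonate | COC(=O)OCC=C | starting material
8 | methyl (2E)-5-(2-methyl-1,3-dioxolan-2-yl)pent-2-en-1-yl carbonate | COC(=O)OC/C=C/CCC1(C)OCCO1 | intermediate
9 | methyl (1R,3R)-1,3-dimethyl-3-[(3S)-5-(2-methyl-1,3-dioxolan-2-yl)pent-1-en-3-yl]-2-oxocyclohexane-1-carboxylate | COC(=O)[C@]1(C)CCC[C@@]([C@H](C=C)CCC2(C)OCCO2)(C)C1=O | intermediate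
10 | spiro-epoxide of 9 at the former ketone carbon (1-oxaspiro[2.5]octane; spiro-centre epimers; not isolated) | COC(=O)[C@]1(C)CCC[C@@]([C@H](C=C)CCC2(C)OCCO2)(C)C13CO3 | intermediate
11 | methyl (1R,3R)-2-formyl-1,3-dimethyl-3-[(3S)-5-(2-methyl-1,3-dioxolan-2-yl)pent-1-en-3-yl]cyclohexane-1-carboxylate (C2 epimers) | COC(=O)[C@]1(C)CCC[C@@]([C@H](C=C)CCC2(C)OCCO2)(C)C1C=O | intermediate
12 | methyl 2-formyl-1,3-dimethyl-3-[5-(2-methyl-1,3-dioxolan-2-yl)-2-oxopentan-3-yl]cyclohexane-1-carboxylate (stereocentres as in 11) | COC(=O)[C@]1(C)CCC[C@@]([C@H](C(C)=O)CCC2(C)OCCO2)(C)C1C=O | intermediate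
13 | methyl 6α-hydroxy-4β,10β-dimethyl-9β-[2-(2-methyl-1,3-dioxolan-2-yl)ethyl]-8-oxo-5α-decalin-4α-carboxylate | COC(=O)[C@]1(C)CCC[C@@]2(C)[C@H]1[C@@H](O)CC(=O)[C@@H]2CCC3(C)OCCO3 | intermediate
14 | methyl 6α-hydroxy-4β,10β-dimethyl-8-methylidene-9β-[2-(2-methyl-1,3-dioxolan-2-yl)ethyl]-5α-decalin-4α-carboxylate | COC(=O)[C@]1(C)CCC[C@@]2(C)[C@H]1[C@@H](O)CC(=C)[C@@H]2CCC3(C)OCCO3 | intermediate
15 | methyl 6α,8α-dihydroxy-4β,8β,10β-trimethyl-9β-[2-(2-methyl-1,3-dioxolan-2-yl)ethyl]-5α-decalin-4α-carboxylate | COC(=O)[C@]1(C)CCC[C@@]2(C)[C@H]1[C@@H](O)C[C@@](C)(O)[C@@H]2CCC3(C)OCCO3 | intermediate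
16 | 6,8-bis-O-TBS ether of 15 | COC(=O)[C@]1(C)CCC[C@@]2(C)[C@H]1[C@@H](O[Si](C)(C)C(C)(C)C)C[C@@](C)(O[Si](C)(C)C(C)(C)C)[C@@H]2CCC3(C)OCCO3 | intermediate
17 | methyl 6α,8α-bis(tert-butyldimethylsilyloxy)-9β-(3,3-dimethoxybutyl)-4β,8β,10β-trimethyl-5α-decalin-4α-carboxylate (not isolated) | COC(=O)[C@]1(C)CCC[C@@]2(C)[C@H]1[C@@H](O[Si](C)(C)C(C)(C)C)C[C@@](C)(O[Si](C)(C)C(C)(C)C)[C@@H]2CCC(C)(OC)OC | intermediate
18 | methyl 6α,8α-bis(tert-butyldimethylsilyloxy)-9β-(3-hydroperoxy-3-methoxybutyl)-4β,8β,10β-trimethyl-5α-decalin-4α-carboxylate (C13 epimers) | COC(=O)[C@]1(C)CCC[C@@]2(C)[C@H]1[C@@H](O[Si](C)(C)C(C)(C)C)C[C@@](C)(O[Si](C)(C)C(C)(C)C)[C@@H]2CCC(C)(OC)OO | intermediate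
19 | methyl 6α,8α-bis(tert-butyldimethylsilyloxy)-9β-[3-(tert-butyldimethylsilylperoxy)-3-methoxybutyl]-4β,8β,10β-trimethyl-5α-decalin-4α-carboxylate (C13 epimers) | COC(=O)[C@]1(C)CCC[C@@]2(C)[C@H]1[C@@H](O[Si](C)(C)C(C)(C)C)C[C@@](C)(O[Si](C)(C)C(C)(C)C)[C@@H]2CCC(C)(OC)OO[Si](C)(C)C(C)(C)C | intermediate
20 | acrolein | C=CC=O | starting material
21 | methyl propiolate | C#CC(=O)OC | starting material
22 | methyl (4S)-4-hydroxyhex-5-en-2-ynoate | C=C[C@H](O)C#CC(=O)OC | intermediate
23 | methyl (2Z,4S)-4-hydroxy-3-methylhexa-2,5-dienoate (not isolated) | C=C[C@H](O)/C(C)=C\C(=O)OC | intermediate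
24 | (5S)-5-ethenyl-4-methylfuran-2(5H)-one | C=C[C@@H]1OC(=O)C=C1C | intermediate
25 | (5S)-4-methyl-5-[(E)-2-(4,4,5,5-tetramethyl-1,3,2-dioxaborolan-2-yl)ethenyl]furan-2(5H)-one | CC1(C)OB(/C=C/[C@@H]2OC(=O)C=C2C)OC1(C)C | intermediate
26 | 6,8-bis-O-TBS, 13-OO-TBS derivative of 27 | COC(=O)[C@]1(C)CCC[C@@]2(C)[C@H]1[C@@H](O[Si](C)(C)C(C)(C)C)C[C@@](C)(O[Si](C)(C)C(C)(C)C)[C@@H]2CC[C@](C)(/C=C/[C@@H]1OC(=O)C=C1C)OO[Si](C)(C)C(C)(C)C | intermediate
27 | CNP0128148.1: methyl 6α,8α-dihydroxy-4β,8β,10β-trimethyl-9β-{(3R,4E)-3-hydroperoxy-3-methyl-5-[(2S)-3-methyl-5-oxo-2,5-dihydrofuran-2-yl]pent-4-en-1-yl}-5α-decalin-4α-carboxylate | COC(=O)[C@]1(C)CCC[C@@]2(C)[C@H]1[C@@H](O)C[C@@](C)(O)[C@@H]2CC[C@](C)(/C=C/[C@@H]1OC(=O)C=C1C)OO | target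

## Step count and risks

Total: 18 steps. Longest linear sequence: 13 steps (1 → 2 → 4 → 9 → 11 → 12 → 13 → 14 → 15 → 16 → 18 → 19 → 26 → 27).

**Step 17 (proposed new method).** The peroxycarbenium ion may fragment, the boronate may be too weak a nucleophile, or the CH3/CH2R face discrimination may be poor. Fallback with known chemistry, setting out from 16 and coming back at 27: the ketal of 16 is hydrolysed (PPTS, acetone/H2O) to the methyl ketone F5, which is methylenated (Ph3P=CH2, THF) to the isopropenyl compound F6. Separately, commercial 4-methylfuran-2(5H)-one is silylated (TMSOTf, Et3N) to 4-methyl-2-(trimethylsilyloxy)furan F7 and γ-allylated (allyl bromide, AgOCOCF3) to racemic 5-allyl-4-methylfuran-2(5H)-one F8. Cross-metathesis of F6 with F8 (second-generation Hoveyda–Grubbs catalyst RuCl2(=CH-C6H4-2-O-iPr)(H2IMes)) gives the trisubstituted 13(14)-alkene F9 as E/Z and C16 isomers. Dye-sensitised photooxygenation (O2, tetraphenylporphyrin, hν; Schenck ene reaction) puts the hydroperoxide on C13 and moves the double bond to C14=C15 (E). This reaction is neither regio- nor stereoselective, so the (13R,16S) bis-silyl hydroperoxide F10 is isolated by HPLC and desilylated with HF·pyridine to 27.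

**Step 5.** The hindered, fully substituted enolate may react slowly with the allyl–iridium species, or the facial selectivity at C10 (anti to the C4 methyl) may be low. Fallback setting out from 4 and 8 and coming back at 9: methanolysis of 8 (K2CO3, MeOH) gives the allylic alcohol F1, and MsCl/Et3N gives the mesylate F2. O-Alkylation of the potassium enolate of 4 (KH, 18-crown-6, THF/HMPA) with F2 gives the allyl enol ether F3. Heating (toluene, 120 °C) brings about a Claisen rearrangement through a chair transition state to 9. Any C9 epimer converges in step 8, where C9 is α to the C8 ketone; C10 diastereomers are separated by chromatography.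

**Step 6.** The ketone lies between two quaternary carbons and the sulfur ylide may not add. Fallback setting out from 9 and coming back at 10: 9 is methylenated with Zn/CH2Br2/TiCl4 to the exocyclic alkene F4. F4 is then epoxidised chemoselectively at its 1,1-disubstituted double bond with dimethyldioxirane (acetone, 0 °C) to give 10, which is rearranged with MgBr2·OEt2 as in step 6.

Further compounds

F1 | step 5 | (2E)-5-(2-methyl-1,3-dioxolan-2-yl)pent-2-en-1-ol | OC/C=C/CCC1(C)OCCO1
F2 | step 5 | (2E)-5-(2-methyl-1,3-dioxolan-2-yl)pent-2-en-1-yl methanesulfonate | CS(=O)(=O)OC/C=C/CCC1(C)OCCO1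
F3 | step 5 | methyl (1R)-1,3-dimethyl-2-{[(2E)-5-(2-methyl-1,3-dioxolan-2-yl)pent-2-en-1-yl]oxy}cyclohex-2-ene-1-carboxylate | COC(=O)[C@]1(C)CCCC(C)=C1OC/C=C/CCC2(C)OCCO2
F4 | step 6 | methyl (1R,3R)-1,3-dimethyl-2-methylidene-3-[(3S)-5-(2-methyl-1,3-dioxolan-2-yl)pent-1-en-3-yl]cyclohexane-1-carboxylate | COC(=O)[C@]1(C)CCC[C@@]([C@H](C=C)CCC2(C)OCCO2)(C)C1=C
F5 | step 17 | methyl 6α,8α-bis(tert-butyldimethylsilyloxy)-4β,8β,10β-trimethyl-9β-(3-oxobutyl)-5α-decalin-4α-carboxylate | COC(=O)[C@]1(C)CCC[C@@]2(C)[C@H]1[C@@H](O[Si](C)(C)C(C)(C)C)C[C@@](C)(O[Si](C)(C)C(C)(C)C)[C@@H]2CCC(C)=O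
F6 | step 17 | methyl 6α,8α-bis(tert-butyldimethylsilyloxy)-4β,8β,10β-trimethyl-9β-(3-methylbut-3-en-1-yl)-5α-decalin-4α-carboxylate | COC(=O)[C@]1(C)CCC[C@@]2(C)[C@H]1[C@@H](O[Si](C)(C)C(C)(C)C)C[C@@](C)(O[Si](C)(C)C(C)(C)C)[C@@H]2CCC(C)=C
F7 | step 17 | 4-methyl-2-(trimethylsilyloxy)furan | C[Si](C)(C)Oc1cc(C)co1
F8 | step 17 | 5-allyl-4-methylfuran-2(5H)-one (racemic) | C=CCC1OC(=O)C=C1C
F9 | step 17 | methyl 6α,8α-bis(tert-butyldimethylsilyloxy)-4β,8β,10β-trimethyl-9β-[(3E)-3-methyl-5-(3-methyl-5-oxo-2,5-dihydrofuran-2-yl)pent-3-en-1-yl]-5α-decalin-4α-carboxylate (E isomer shown; formed with Z and C16 isomers) | COC(=O)[C@]1(C)CCC[C@@]2(C)[C@H]1[C@@H](O[Si](C)(C)C(C)(C)C)C[C@@](C)(O[Si](C)(C)C(C)(C)C)[C@@H]2CC/C(C)=C/CC3OC(=O)C=C3C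
F10 | step 17 | 6,8-bis-O-TBS ether of 27 (free 13-hydroperoxide; 13R,14E,16S) | COC(=O)[C@]1(C)CCC[C@@]2(C)[C@H]1[C@@H](O[Si](C)(C)C(C)(C)C)C[C@@](C)(O[Si](C)(C)C(C)(C)C)[C@@H]2CC[C@](C)(/C=C/[C@@H]3OC(=O)C=C3C)OO
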